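The stray impurity in flask gamma outweighs its free catalyst, 0.19 mM against 0.14 mM. Gamma is the flask asked about, and beta is the same charge run hotter.

| setting | gamma | beta | flask |
|---|---|---|---|
| starting material | 0.023 M | 0.023 M | 0.023 M |
| protic impurity | 1.15 mM | 1.15 mM | 1.15 mM |
| free catalyst | 0.14 mM | 0.14 mM | 0.14 mM |
| stray impurity | 0.19 mM | 0.19 mM | 0.19 mM |
| added ligand | 0.12 mM | 0.12 mM | 0.12 mM |
| temperature | 60 °C | 66 °C | 60 °C |
| remark | the very flask that is asked about, followed so far | run made earlier |  |
| time |  |  | 10 h |

| run | time / h | product / % | starting material / % |
|---|---|---|---|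
| gamma | 0.833 | 7.4 | 88.0 |
| gamma | 1.50 | 8.0 | 85.9 |
| gamma | 2.50 | 9.5 | 85.2 |
| gamma | 3.00 | 10.3 | 85.0 |
| gamma | 4.00 | 10.6 | 84.8 |
| gamma | 5.00 | 11.2 | 84.1 |
| gamma | 6.00 | 11.2 | 83.9 |
| beta | 0.833 | 9.6 | 84.9 |
| beta | 1.50 | 11.8 | 82.7 |
| beta | 2.50 | 12.8 | 81.6 |
| beta | 3.00 | 13.3 | 81.4 |
| beta | 4.00 | 13.2 | 80.9 |
| beta | 5.00 | 13.8 | 81.3 |
| beta | 6.00 | 14.2 | 81.1 |

(readings scatter by 0.3 percentage points)

- east: at 10 h take out 90 % of the product then present, then wait 3.0 h
- north-east: change nothing and wait 3.0 h more
- south: at 10 h raise the temperature by 25 K, then wait 3.0 h
- west: at 10 h add free catalyst, 50.0 % of the amount charged, then wait 3.0 h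

- what is taken out of product is counted as made
- additions bring no volume worth counting

1. product, in percent of the starting material first charged, at 10 h
2. what to do for the largest gain in product; "none" if nothing gains more than 2 percentage points (east / north-east / south / west / none)
3. product present, with what was taken out counted in, in percent of the starting material first charged, after east
4. product present, with what was taken out counted in, in percent of the starting material first charged, after north-east

Two chemists read gamma's flat tail differently. The first sees equilibrium. Let s be product over product plus starting material, read at 6.00 h: 11.8 %. If the mixture refills to that share within 3.0 h, east should count about 20.1 %.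

The second sees a catalyst killed by the stray impurity, one for one. Define the surplus D as the stray impurity charged minus the free catalyst charged: 0.0500 mM. On that count, positive D makes the catalyst the limiting reagent of the poisoning, and D is what stays of the stray impurity. On the same count, negative D means the stray impurity goes first and catalyst survives. Gamma's D is positive, so on this count waiting and removal should gain little. West's dose is 0.0700 mM, larger than D, so 0.0200 mM of it should outlast the stray impurity.

The forecast takes the second side, on its own grounds: “It looks more like catalyst being lost, probably to the stray impurity.” It gives 12 % now, 12.6 % after east, 12.2 % after north-east, and chooses west. The surplus D is our count, not the forecast's.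

Flask gamma gives 11.4 % at 10 h, 11.4 % after east and 11.4 % after north-east, and the best move is west, worth 12 percentage points. The forecast stands. The first chemist's view keeps one step that does run back, the binding of starting material to free catalyst: the falling back of catalyst intermediate A moves the shown readings by 37 scatters, root mean square. Gamma's stray impurity at 10 h stands at 0.0503 mM, close to D, and west's 0.0700 mM is larger.

    free catalyst + stray impurity → spent catalyst (k = 2050 /M/min, Ea = 49.0 kJ/mol)
    catalyst intermediate B → free catalyst + product (k = 23.6 /min, Ea = 77.0 kJ/mol)
    free catalyst + added ligand ⇌ idle complex, settled at all times (K = 88000 /M, ΔH = −29.0 kJ/mol)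
    starting material + free catalyst ⇌ catalyst intermediate A (K = 130 /M, k = 480 /M/min, Ea = 52.0 kJ/mol, ΔH = 8.00 kJ/mol)
    starting material + protic impurity → quenched substrate (k = 807 /M/min, Ea = 53.0 kJ/mol)
    catalyst intermediate A → catalyst intermediate B (k = 2.57 /min, Ea = 98.0 kJ/mol)
    (constants at 60 °C)

A neighbour of flask gamma holds 7.6 × 10⁻⁵ M of stray impurity, so its D is −0.0640 mM, negative, and the count allows 54.3 % of the catalyst to be lost. Computed at 10 h, that neighbour has spent catalyst 54.3 %, stray impurity 0 % of its charge, and product 59.8 %.

The readings are calculated for an exercise.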